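Early on, the two runs climbed together: at 15.0 min dusk read 10.5% and dawn 11.7%, though dawn held half the Q.

| flask | G | L | Q | remark | time | volume of the second phase over the first |
|---|---|---|---|---|---|---|
| dusk | 0.32 M | 0.48 M | 0.016 M | the very flask that is asked about, followed so far |  |  |
| dawn | 0.32 M | 0.48 M | 0.0080 M | run made earlier |  |  |
| flask | 0.32 M | 0.480 M | 0.0160 M |  | 2.5 h | 1.0 |

| run | time / min | X / % |
|---|---|---|
| dusk | 3.00 | 4.5 |
| dusk | 10.0 | 7.8 |
| dusk | 15.0 | 10.5 |
| dusk | 25.0 | 14.4 |
| dusk | 40.0 | 18.1 |
| dusk | 50.0 | 18.0 |
| dusk | 60.0 | 20.2 |
| dawn | 8.00 | 7.5 |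
| dawn | 15.0 | 11.7 |
| dawn | 25.0 | 15.3 |
| dawn | 30.0 | 16.6 |
| dawn | 40.0 | 19.1 |
| dawn | 50.0 | 17.8 |
| dawn | 60.0 | 18.6 |

(scatter of a reading: 1 percentage point)

- in the second phase: L; everything else is in the first
- charges count per volume of the first phase; a concentration in a rate is the amount of a species over the volume of its own phase; every rate counts per litre of the first phase
- the numbers in the tables scatter with a standard deviation of 1 percentage point
- the earlier runs hold the two phases in the same ratio of volumes as the flask asked about

- how much X there is at 2.5 h, in percent of the G charged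
- the change that raises the amount of X at 2.5 h, in percent of the G charged most ("none" if none brings more than 2 percentage points) (Wednesday's / Tuesday's / none)
- amount of X at 2.5 h, in percent of the G charged, after Wednesday's

How far was the dusk flask from its plateau at the time asked? The readings of both runs from 40.0 min on averaged 18.6%. From that and the mean at 15.0 min I took the settling time τ, the time in which the gap to the plateau shrinks by a factor e (the time constant of a first-order approach): 16.6 min.

Those last readings centre on 50.0 min, so I put the plateau at 19.6%. The asked 2.5 h is 9.04 settling times, which by this estimate leaves a gap of 0.0023 percentage points, far below the 2 points that counts. So I committed to 19.6%, and I expected no gain above 2 points from Tuesday's, which I took merely to shorten τ.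

What could lift the plateau, then? I judged G not short, with an estimated 0.0627 M of X against 0.32 M charged, so I chose Wednesday's, more L.

The forecast gave 20%, Wednesday's and 33%: “This looks like an equilibrium approached through L transfer.”

The flask gave 19.8% at 2.5 h, and Wednesday's brought 6.6 points, to 26.4%, while Tuesday's brought 0 points.

    G + Z → X (k = 7.89 × 10⁻⁴ /M/s)
    Z + X → J (k = 0.00140 /M/s)
    Z ⇌ L, rate k3*([Z] - [L]/K3) per volume of the first phase (partition coefficient = 0.711, kL = 0.0412 /s)
    Z + Q → E (k = 0.0348 /M/s)
    Z → D (k = 9.55 × 10⁻⁴ /s)

At 2.50 h the flask held 0.0653% of its charge of L and 0.361 M of D. With τ, X at 0.625 h reckons to 17.7%, and the flask held 17.2%. For the same flask read at 1.5 h, τ gives 19.7%, and that reading held 19.5%.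

Readings and results stem from a simulated flask with made-up constants, and the scatter is random.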